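Each half of the twofold-symmetric target is a 3-methylquinolizidin-2-one. The plan rests on reading its ring A (N5–C4–C3–C2–C1–C9a) as a β-lactam (amide bond N5–C2 across C9a–C1) into which an isopropenyl unit (C3, C4) has been inserted. The precursor is a 16-membered bis-β-lactam made by head-to-tail dialkylation of an enantiopure bicyclic azetidinone. In one operation two isopropenyllithium units open both azetidinones at C2 and each freed amine adds to its new enone (6-endo aza-Michael), so both four-membered rings grow by two carbons and the target is reached. The step exploits the two β-amino ketone units N5–C4–C3(CH3)–C2=O and the symmetry; C9 comes from an auxiliary-controlled Michael addition, C9a from a cis-selective reduction.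

Key step: step 10

Locants: every half is numbered as an octahydro-2H-quinolizin-2-one (C1, C2=O, C3–CH3, C4, N5, C6–C9, C9a; ring A = N5, C4, C3, C2, C1, C9a; ring B = N5, C6–C9, C9a). The same atom labels are used for all precursors.

Remark on the chemistry (assumption): C1 and C3 are α to the ketone and are taken to equilibrate under mild base to the all-equatorial arrangement that the target shows (H1 and H3 cis, both trans to H9a), so only C9 and C9a need kinetic control.

**Route**

Step 1
Reactants: 1 7-chloroheptanoic acid; 2 (4R)-4-benzyl-1,3-oxazolidin-2-one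
Product: 4 (4R)-4-benzyl-3-(7-chloroheptanoyl)-1,3-oxazolidin-2-one, via mixed pivalic anhydride 3 (not isolated)
Conditions: PivCl, Et3N, THF, −20 °C; then LiCl, 2, −20 °C to rt
Reagents that add atoms: none
Why: N-Acylation of the oxazolidinone through the mixed pivalic anhydride (LiCl/Et3N method) attaches the chain to the chiral auxiliary without forming a stereocentre.

Step 2
Reactants: 4 (4R)-4-benzyl-3-(7-chloroheptanoyl)-1,3-oxazolidin-2-one; 5 acrylonitrile
Product: 7 (4R)-4-benzyl-3-[(2S)-7-chloro-2-(2-cyanoethyl)heptanoyl]-1,3-oxazolidin-2-one, via Cl3Ti Z-enolate 6 (not isolated)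
Conditions: TiCl4, i-Pr2NEt, CH2Cl2, 0 °C; then 5, 0 °C to rt
Reagents that add atoms: none
Why: Auxiliary-controlled Michael addition of a chelated (Z)-titanium enolate: the C4 benzyl group of the oxazolidinone blocks one enolate face, so acrylonitrile bonds to the other and the new centre C9 should form as (S).

Step 3
Reactants: 7 (4R)-4-benzyl-3-[(2S)-7-chloro-2-(2-cyanoethyl)heptanoyl]-1,3-oxazolidin-2-one
Product: 9 (3S)-3-(5-chloropentyl)piperidin-2-one, via primary amine 8 (not isolated)
Conditions: H2 (4 atm), Raney Ni, EtOH, rt to 50 °C
Reagents that add atoms: none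
Why: Catalytic hydrogenation of the nitrile gives the primary amine, which attacks the exocyclic imide carbonyl through a six-membered transition state (intramolecular aminolysis) to close ring B as the δ-lactam and release the auxiliary; the neutral conditions should leave C9 and the alkyl chloride untouched.

Step 4
Reactants: 9 (3S)-3-(5-chloropentyl)piperidin-2-one
Product: 10 (3S)-3-(5-chloropentyl)piperidine-2-thione
Conditions: Lawesson's reagent, THF, rt to 50 °C
Reagents that add atoms: Lawesson's reagent, COc1ccc(cc1)P1(=S)SP(=S)(S1)c1ccc(OC)cc1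
Why: Thionation of a secondary lactam with Lawesson's reagent, which does not touch the alkyl chloride or the stereocentre.

Step 5
Reactants: 10 (3S)-3-(5-chloropentyl)piperidine-2-thione; 11 ethyl bromoacetate
Product: 13 ethyl (2Z)-[(3S)-3-(5-chloropentyl)piperidin-2-ylidene]acetate, via S-alkyl thioimidate hydrobromide 12 (not isolated)
Conditions: 11, CH2Cl2, rt; then PPh3, Et3N, MeCN, rt to 50 °C
Reagents that add atoms: none
Why: Eschenmoser sulfide contraction: S-alkylation by the α-bromo ester, then base-induced C–C bond formation at C9a and transfer of sulfur to PPh3, gives the vinylogous carbamate, whose (Z) geometry is fixed by the N–H···O=C hydrogen bond, while C9 is not acidic enough for Et3N.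

Step 6
Reactants: 13 ethyl (2Z)-[(3S)-3-(5-chloropentyl)piperidin-2-ylidene]acetate
Product: 15 ethyl [(2S,3S)-3-(5-chloropentyl)piperidin-2-yl]acetate, via iminium acetate 14 (not isolated)
Conditions: NaBH(OAc)3, AcOH, MeCN, 0 °C to rt; aq. NaHCO3
Reagents that add atoms: none
Why: Ionic reduction of a vinylogous carbamate (C-protonation, then hydride transfer): in iminium ion 14 allylic 1,2-strain with the CH2CO2Et group holds the C9 chain pseudoaxial, and hydride attacks C9a axially and anti to it, so the new centre C9a should form cis to C9 (2S,3S).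

Step 7
Reactants: 15 ethyl [(2S,3S)-3-(5-chloropentyl)piperidin-2-yl]acetate
Product: 17 (5S,6S)-5-(5-chloropentyl)-1-azabicyclo[4.2.0]octan-8-one, via N-chloromagnesium amide 16 (not isolated)
Conditions: t-BuMgCl, THF, 0 °C to rt; aq. NH4Cl
Reagents that add atoms: none
Why: Grignard-mediated β-lactam synthesis (Breckpot type): the magnesium amide attacks the ester in a 4-exo-trig closure and ethoxide leaves, with both stereocentres untouched.

Step 8
Reactants: 17 (5S,6S)-5-(5-chloropentyl)-1-azabicyclo[4.2.0]octan-8-one
Product: 18 (5S,6S)-5-(5-iodopentyl)-1-azabicyclo[4.2.0]octan-8-one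
Conditions: NaI, acetone, reflux
Reagents that add atoms: sodium iodide NaI, [Na+].[I-]
Why: Finkelstein halide exchange (NaCl precipitates from acetone) turns the chloride, which was inert in all earlier steps, into the iodide needed for enolate alkylation.

Step 9
Reactants: 18 (5S,6S)-5-(5-iodopentyl)-1-azabicyclo[4.2.0]octan-8-one (two molecules)
Product: 21 twofold-symmetric 16-membered bis-β-lactam (two (5S,6R,7R)-1-azabicyclo[4.2.0]octan-8-one units, C7 of each joined to C5 of the other by a (CH2)5 chain), via lithium enolate 19 (not isolated), via linear dimer lithium enolate 20 (not isolated)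
Conditions: LiN(i-Pr)2, THF–DMPU, 0.01 M, −78 °C, then −78 to −10 °C; aq. NH4Cl
Reagents that add atoms: none
Why: Head-to-tail cyclodimerisation by twofold lactam-enolate alkylation: each enolate is alkylated by the primary iodide of a second molecule on the face away from ring B (anti to the C9a–C9 bond), which should set C1 as (R) with H1 trans to H9a, and the second, intramolecular alkylation closes the 16-membered ring, favoured over oligomers by dilution and over self-closure by the strain of an eight-membered ring.

Step 10
Reactants: 21 twofold-symmetric 16-membered bis-β-lactam; 22 2-bromopropene (two molecules)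
Product: 26 target CNP0268544.6 (twofold-symmetric 16-membered dimer of (1R,3S,9S,9aR)-3-methyloctahydro-2H-quinolizin-2-one, C1 of each unit joined to C9 of the other by a (CH2)5 chain), via isopropenyllithium 23 (not isolated), via dilithium bis-carbinolamine alkoxide 24 (not isolated), via bis-amino enone 25 (not isolated)
Conditions: 22 (2.2 equiv), t-BuLi (4.4 equiv), Et2O, −78 °C; then 21, THF, −78 to −20 °C; aq. NH4Cl; then K2CO3, MeOH, rt
Reagents that add atoms: none
Why: One isopropenyllithium per lactam, two per molecule of 21, adds to the strained, weakly conjugated bridgehead-amide carbonyl (C2), and adduct 24 collapses with cleavage of the N5–C2 bond, so each azetidinone is opened to a secondary amine and an isopropenyl ketone (25). The amine then adds to the terminal CH2 of its enone in a 6-endo-trig aza-Michael closure, which joins N5 to the new C4 and turns the four-membered ring N5–C9a–C1–C2 into the six-membered ring N5–C4–C3–C2–C1–C9a, a two-carbon ring expansion that runs twice in one flask. The closest known reactions are the β-amino ketone synthesis from β-lactams with organolithium reagents and the cyclisation of amino vinyl ketones to piperidin-4-ones and quinolizidin-2-ones. C9 and C9a are carried over unchanged from 21, while the new centre C3 and the epimerisable C1 are set under thermodynamic control by K2CO3/MeOH, which should place methyl and chain equatorial on the chair of ring A (H1 and H3 cis, both trans to H9a). The step needs addition to C=O to outrun deprotonation at C1 and only one addition per carbonyl: the sp2 organolithium is a weak base, C1–H is tertiary and hindered, the adduct is an unreactive alkoxide until it opens, and the opened amine should close onto the enone faster than a second organolithium can add.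

**Compound list**

1 | 7-chloroheptanoic acid | OC(=O)CCCCCCCl | starting material
2 | (4R)-4-benzyl-1,3-oxazolidin-2-one | O=C1N[C@H](Cc2ccccc2)CO1 | starting material
3 | 7-chloroheptanoic pivalic anhydride | CC(C)(C)C(=O)OC(=O)CCCCCCCl | intermediate
4 | (4R)-4-benzyl-3-(7-chloroheptanoyl)-1,3-oxazolidin-2-one | O=C(CCCCCCCl)N1[C@H](Cc2ccccc2)COC1=O | intermediate
5 | acrylonitrile | C=CC#N | starting material
6 | Cl3Ti (Z)-enolate of 4 | Cl[Ti](Cl)(Cl)O/C(=C\CCCCCCl)N1[C@H](Cc2ccccc2)COC1=O | intermediate
7 | (4R)-4-benzyl-3-[(2S)-7-chloro-2-(2-cyanoethyl)heptanoyl]-1,3-oxazolidin-2-one | N#CCC[C@H](CCCCCCl)C(=O)N1[C@H](Cc2ccccc2)COC1=O | intermediate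
8 | (4R)-3-[(2S)-2-(3-aminopropyl)-7-chloroheptanoyl]-4-benzyl-1,3-oxazolidin-2-one | NCCC[C@H](CCCCCCl)C(=O)N1[C@H](Cc2ccccc2)COC1=O | intermediate
9 | (3S)-3-(5-chloropentyl)piperidin-2-one | O=C1NCCC[C@@H]1CCCCCCl | intermediate
10 | (3S)-3-(5-chloropentyl)piperidine-2-thione | S=C1NCCC[C@@H]1CCCCCCl | intermediate
11 | ethyl bromoacetate | CCOC(=O)CBr | starting material
12 | ethyl {[(3S)-3-(5-chloropentyl)-3,4,5,6-tetrahydropyridin-2-yl]sulfanyl}acetate hydrobromide | CCOC(=O)CSC1=[NH+]CCC[C@@H]1CCCCCCl.[Br-] | intermediate
13 | ethyl (2Z)-[(3S)-3-(5-chloropentyl)piperidin-2-ylidene]acetate | CCOC(=O)/C=C1\NCCC[C@@H]1CCCCCCl | intermediate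
14 | (3S)-3-(5-chloropentyl)-2-(2-ethoxy-2-oxoethyl)-3,4,5,6-tetrahydropyridinium acetate | CCOC(=O)CC1=[NH+]CCC[C@@H]1CCCCCCl.CC(=O)[O-] | intermediate
15 | ethyl [(2S,3S)-3-(5-chloropentyl)piperidin-2-yl]acetate (2,3-cis) | CCOC(=O)C[C@@H]1NCCC[C@@H]1CCCCCCl | intermediate
16 | N-chloromagnesium amide of 15 | CCOC(=O)C[C@@H]1N([Mg]Cl)CCC[C@@H]1CCCCCCl | intermediate
17 | (5S,6S)-5-(5-chloropentyl)-1-azabicyclo[4.2.0]octan-8-one | O=C1C[C@H]2[C@@H](CCCCCCl)CCCN12 | intermediate
18 | (5S,6S)-5-(5-iodopentyl)-1-azabicyclo[4.2.0]octan-8-one | O=C1C[C@H]2[C@@H](CCCCCI)CCCN12 | intermediate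
19 | lithium enolate of 18 (C7=C8–OLi; ring centres as in 18) | [Li]OC1=C[C@H]2[C@@H](CCCCCI)CCCN12 | intermediate
20 | lithium enolate of the linear head-to-tail dimer (C7 of one β-lactam bonded to the pentyl terminus of the other; one C–I end and one enolate left) | [Li]OC1=C[C@H]2[C@@H](CCCCC[C@H]3C(=O)N4CCC[C@H](CCCCCI)[C@H]34)CCCN12 | intermediate
21 | twofold-symmetric 16-membered bis-β-lactam; two (5S,6R,7R)-1-azabicyclo[4.2.0]octan-8-one units, C7 of each joined to C5 of the other by (CH2)5 | O=C1N2CCC[C@@H]3CCCCC[C@H]4C(=O)N5CCC[C@H](CCCCC[C@@H]1[C@@H]32)[C@H]45 | intermediate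
22 | 2-bromopropene | CC(Br)=C | starting material
23 | isopropenyllithium | [Li]C(C)=C | intermediate
24 | dilithium salt of the twofold isopropenyl adduct of 21 (each former lactam carbon carries OLi and isopropenyl; configuration at these two carbons not defined) | [Li]OC1(C(C)=C)N2CCC[C@@H]3CCCCC[C@H]4C(O[Li])(C(C)=C)N5CCC[C@H](CCCCC[C@@H]1[C@@H]32)[C@H]45 | intermediate
25 | macrocyclic bis(amino enone): 16-membered carbocycle, each half with a piperidine (ring B, N–H) fused at C9–C9a and a 2-methylprop-2-enoyl group on C1 | C=C(C)C(=O)[C@H]1[C@@H]2NCCC[C@@H]2CCCCC[C@@H](C(=O)C(C)=C)[C@@H]2NCCC[C@@H]2CCCCC1 | intermediate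
26 | CNP0268544.6; twofold-symmetric 16-membered dimer of (1R,3S,9S,9aR)-3-methyloctahydro-2H-quinolizin-2-one, C1 of each unit joined to C9 of the other by (CH2)5 | C[C@H]1CN2CCC[C@@H]3CCCCC[C@H]4C(=O)[C@@H](C)CN5CCC[C@H](CCCCC[C@@H](C1=O)[C@@H]32)[C@H]45 | target

**Step count and risks**

Total step count: 10. Longest linear sequence: 10 steps (1 to 26).

Steps most likely to fail:

1. Step 10. The organolithium may remove the C1 proton instead of adding to the carbonyl, may add a second time to the liberated enone before the amine closes the ring, or the adduct may not open cleanly. Prolonged exposure to base may also scramble C9a through retro-Michael opening of the N5–C9a bond. Fallback (sets out from 21, comes back at 25): acid methanolysis (HCl, MeOH, reflux; then aq. NaHCO3) opens both β-lactams to the macrocyclic bis(β-amino methyl ester) F1. Treatment with MeNH(OMe)·HCl and i-PrMgCl in THF at −20 °C converts F1 into the macrocyclic bis(N-methoxy-N-methylamide) F2. Excess isopropenylmagnesium bromide (CH2=C(CH3)MgBr, THF, 0 °C) followed by aqueous NH4Cl then gives the bis(amino enone) 25, which closes and equilibrates to 26 under the K2CO3/MeOH conditions of step 10. Here the ketone is made by a Weinreb ketone synthesis on an open-chain amide, so no carbanion has to attack the lactam.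

2. Step 9. Chain growth to oligomers may outrun ring closure, one molecule may close on itself to an eight-membered ring, or proton exchange between enolate and alkylated lactam may stop the sequence halfway. Fallback (sets out from 17 and 18, comes back at 20): chloride 17, used in excess, is deprotonated with LiN(i-Pr)2 (THF–DMPU, −78 °C) and alkylated by iodide 18 to the linear chloro dimer F3. NaI in refluxing acetone gives the linear iodo dimer F4. Slow addition of F4 to LiN(i-Pr)2 at high dilution (0.001 M, −78 to −10 °C) deprotonates the remaining CH2 lactam to enolate 20, which closes the 16-membered ring to 21. The two C–C bonds are thus made one after the other and only the ring closure is run dilute.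

3. Step 7. The 4-exo closure to the strained bicyclic β-lactam may be slow, so that intermolecular acylation to oligoamides or base-induced retro-Michael opening of the β-amino ester competes. Fallback (sets out from 15, comes back at 17): saponification (LiOH, THF–H2O, rt; neutralisation) gives [(2S,3S)-3-(5-chloropentyl)piperidin-2-yl]acetic acid F5, which is cyclodehydrated with 2-chloro-1-methylpyridinium iodide and Et3N in dilute MeCN at reflux; the carboxyl group is activated instead of an amide anion attacking an ester.

Further compounds
F1 | step 10 | macrocyclic bis(β-amino methyl ester): 16-membered carbocycle, each half with a fused piperidine (N–H) at C9–C9a and CO2CH3 on C1 | COC(=O)[C@H]1[C@@H]2NCCC[C@@H]2CCCCC[C@@H](C(=O)OC)[C@@H]2NCCC[C@@H]2CCCCC1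
F2 | step 10 | macrocyclic bis(N-methoxy-N-methylamide) corresponding to F1 | CON(C)C(=O)[C@H]1[C@@H]2NCCC[C@@H]2CCCCC[C@@H](C(=O)N(C)OC)[C@@H]2NCCC[C@@H]2CCCCC1
F3 | step 9 | linear chloro dimer: C7 of the 17-derived β-lactam bonded to the pentyl terminus of the 18-derived β-lactam, 5-chloropentyl end retained | O=C1C[C@H]2[C@@H](CCCCC[C@H]3C(=O)N4CCC[C@H](CCCCCCl)[C@H]34)CCCN12
F4 | step 9 | linear iodo dimer (iodide in place of the chloride of F3) | O=C1C[C@H]2[C@@H](CCCCC[C@H]3C(=O)N4CCC[C@H](CCCCCI)[C@H]34)CCCN12
F5 | step 7 | [(2S,3S)-3-(5-chloropentyl)piperidin-2-yl]acetic acid | OC(=O)C[C@@H]1NCCC[C@@H]1CCCCCCl
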